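**Retrosynthetic overview**
1. Esters last: C2 angelate (mixed anhydride) and C6 4-hydroxybenzoate (carbodiimide) on a 2-O-PMB daucene-4β,6α-diol core.
2. Cycloheptene: ring-closing metathesis (C8=C9) of a C1-allyl/C6-methallyl diene; C6 carbinol by chelation-controlled methallyl addition to a C5 aldehyde.
3. Key bond C1–C10 (quaternary C1): anionic oxy-Cope [3,3] rearrangement of the allyl adduct of a cyclopentene-1-carbaldehyde; C5 by equilibration of the aldehyde.
4. Cyclopentene: ozonolysis/intramolecular aldol ring contraction of a p-menth-1-ene-4,6-diol derivative.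
5. Diol from (S)-(+)-terpinen-4-ol by SeO2 ene/[2,3] allylic oxidation. Ring order: five-membered ring first, seven-membered ring last.

Assumption: (S)-(+)-terpinen-4-ol is bought as the single enantiomer; daucane numbering of the target (C1 = ring-fusion C–CH3, C2 = CH–O-angelate, C4 = C(OH)iPr, C5 = ring-fusion CH, C6 = CH–O-aroyl, C8=C9 alkene; β = face of the C1 methyl) is used for all intermediates.

Step 1
Reactants: 1 (S)-(+)-terpinen-4-ol
Product: 2 (1R,3R)-4-methyl-1-(propan-2-yl)cyclohex-4-ene-1,3-diol (cis-diol)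
Conditions: SeO2 (0.3 equiv), t-BuOOH (2.5 equiv), CH2Cl2, 0 °C → rt
Reagents that add atoms: selenium dioxide O=[Se]=O (oxygen carrier); tert-butyl hydroperoxide CC(C)(C)OO (stoichiometric oxygen source)
Why: Riley allylic oxidation (ene reaction, then [2,3]-sigmatropic shift of the allylseleninic acid) oxidises the ring CH2 next to the methyl-bearing alkene carbon and returns the double bond to its place, so no symmetric allyl intermediate can racemise C4; the [2,3] shift delivers O pseudo-axially, cis to the axial tertiary OH (iPr equatorial), which sets C2.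

Step 2
Reactants: 2 cis-diol
Product: 4 {[(1R,5R)-5-[(4-methoxybenzyl)oxy]-4-methyl-1-(propan-2-yl)cyclohex-3-en-1-yl]oxy}trimethylsilane, via mono-PMB ether 3 (not isolated)
Conditions: NaH (2.2 equiv), PMBCl (1.05 equiv), Bu4NI (cat.), THF/DMF, 0 °C → rt; then TMSCl, 0 °C
Reagents that add atoms: 4-methoxybenzyl chloride COc1ccc(CCl)cc1; chlorotrimethylsilane C[Si](C)(C)Cl
Why: Williamson etherification occurs only at the less hindered secondary allylic alkoxide, and the remaining tertiary alkoxide is capped in the same pot as a TMS ether so that step 3 meets no free γ-hydroxy ketone/β-hydroxy aldehyde; no stereocentre is touched.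

Step 3
Reactants: 4 PMB/TMS bis-ether
Product: 7 (3R,5R)-5-hydroxy-3-[(4-methoxybenzyl)oxy]-2-methyl-5-(propan-2-yl)cyclopent-1-ene-1-carbaldehyde, via keto-aldehyde 5 (not isolated), via TMS-protected enal 6 (not isolated)
Conditions: O3, CH2Cl2, −78 °C (indicator end-point); Me2S, → rt; then piperidine, AcOH (cat.), rt; then citric acid, MeOH, 0 °C
Reagents that add atoms: ozone [O-][O+]=O
Why: Ozonolysis of the only C=C gives the 1,6-keto-aldehyde, whose aldehyde enamine closes onto the methyl ketone (amine-catalysed intramolecular aldol condensation, five-membered ring) and dehydrates to the tetrasubstituted enal, contracting the p-menthene to the cyclopentene with C6 as CHO on C5; mild acid then frees the tertiary OH, and no new stereocentre is formed.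

Step 4
Reactants: 7 hydroxy-enal; 8 allylmagnesium bromide
Product: 9 1-[(3R,5R)-5-hydroxy-3-[(4-methoxybenzyl)oxy]-2-methyl-5-(propan-2-yl)cyclopent-1-en-1-yl]but-3-en-1-ol (both carbinol epimers)
Conditions: 8 (2.3 equiv), THF, −78 °C; aq NH4Cl
Reagents that add atoms: allylmagnesium bromide C=CC[Mg]Br
Why: Grignard 1,2-addition to the enal (the first equivalent is consumed by the tertiary OH); the new carbinol centre is left as a mixture because it is destroyed in step 5.

Step 5
Reactants: 9 dienol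
Product: 13 (1R,2R,3R,5R)-5-hydroxy-3-[(4-methoxybenzyl)oxy]-2-methyl-2-(prop-2-en-1-yl)-5-(propan-2-yl)cyclopentane-1-carbaldehyde (CHO, 2-CH3, 3-OPMB and 5-OH all β; allyl and iPr α), via dipotassium enolate 10 (not isolated), via bis-TES enol ether 11 (not isolated), via TES-protected aldehyde 12 (not isolated)
Conditions: KH (2.5 equiv), 18-crown-6, THF, 0 °C → rt; TESCl, −78 → 0 °C; then K2CO3, MeOH, 0 °C; then 1 M HCl, THF, 0 °C
Reagents that add atoms: none
Why: Anionic oxy-Cope rearrangement ([3,3]-sigmatropic) of the 1,5-dien-3-olate forms the C1–C10 bond and the quaternary centre, the allyl terminus reaching C1 on the α-face anti to the adjacent 2β-OPMB and the 4β-alkoxide (an oxide that cannot β-eliminate from the enolate); O-silylation, then base methanolysis of the enol ether equilibrates C5 to the epimer with CHO β (trans to the flanking allyl and isopropyl groups) while the tertiary OTES blocks retro-aldol, and acid finally removes that TES group.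

Step 6
Reactants: 13 hydroxy-aldehyde; 14 (2-methylallyl)magnesium chloride
Product: 15 (1S)-1-[(1S,2R,3R,5R)-5-hydroxy-3-[(4-methoxybenzyl)oxy]-2-methyl-2-(prop-2-en-1-yl)-5-(propan-2-yl)cyclopentyl]-3-methylbut-3-en-1-ol
Conditions: 14 (3 equiv), CH2Cl2/THF, −78 → −40 °C; aq NH4Cl
Reagents that add atoms: (2-methylallyl)magnesium chloride CC(=C)C[Mg]Cl
Why: Chelation-controlled (Cram-chelate) Grignard addition: the magnesium alkoxide of the 4β-OH binds the aldehyde oxygen in a six-membered chelate and the methallyl group adds to the exposed face anti to C1, setting C6 as S (6α-OH, 4,6-anti).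

Step 7
Reactants: 15 diene diol
Product: 16 (1R,3R,3aS,4S,8aR)-1-[(4-methoxybenzyl)oxy]-6,8a-dimethyl-3-(propan-2-yl)-1,2,3,3a,4,5,8,8a-octahydroazulene-3,4-diol
Conditions: Grubbs II (5 mol %), CH2Cl2 (5 mM), 40 °C
Reagents that add atoms: none
Why: Ring-closing metathesis between the allyl and the 1,1-disubstituted methallyl alkene closes the trans-fused cycloheptene and creates the trisubstituted C8=C9 bond; no stereocentre is formed.

Step 8
Reactants: 16 bicyclic diol; 17 4-[(tert-butyldimethylsilyl)oxy]benzoic acid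
Product: 18 (1R,3R,3aS,4S,8aR)-3-hydroxy-1-[(4-methoxybenzyl)oxy]-6,8a-dimethyl-3-(propan-2-yl)-1,2,3,3a,4,5,8,8a-octahydroazulen-4-yl 4-[(tert-butyldimethylsilyl)oxy]benzoate
Conditions: 17, DCC, DMAP (cat.), CH2Cl2, rt
Reagents that add atoms: 4-[(tert-butyldimethylsilyl)oxy]benzoic acid CC(C)(C)[Si](C)(C)Oc1ccc(cc1)C(O)=O
Why: Steglich esterification acylates the secondary 6α-OH with retention; the tertiary 4-OH does not react.

Step 9
Reactants: 18 PMB ether
Product: 19 (1R,3R,3aS,4S,8aR)-1,3-dihydroxy-6,8a-dimethyl-3-(propan-2-yl)-1,2,3,3a,4,5,8,8a-octahydroazulen-4-yl 4-[(tert-butyldimethylsilyl)oxy]benzoate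
Conditions: DDQ, CH2Cl2/pH 7 buffer, 0 °C → rt
Reagents that add atoms: none
Why: Oxidative PMB-ether cleavage (benzylic hydride abstraction, hydrolysis of the hemiacetal) frees the 2β-OH without touching the ester, the aryl silyl ether or the alkene.

Step 10
Reactants: 19 diol ester; 20 angelic acid
Product: 21 (1R,3R,3aS,4S,8aR)-3-hydroxy-6,8a-dimethyl-1-{[(2Z)-2-methylbut-2-enoyl]oxy}-3-(propan-2-yl)-1,2,3,3a,4,5,8,8a-octahydroazulen-4-yl 4-[(tert-butyldimethylsilyl)oxy]benzoate
Conditions: 20, 2,4,6-Cl3C6H2COCl, Et3N, toluene, rt; then 19, 80 °C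
Reagents that add atoms: angelic acid C/C=C(/C)C(O)=O
Why: Yamaguchi-type acylation with the preformed mixed anhydride, run without DMAP, esterifies the hindered secondary 2β-OH while keeping the Z (angelate) geometry; the tertiary OH is inert.

Step 11
Reactants: 21 silyl-protected diester
Product: 22 target, (1R,3R,3aS,4S,8aR)-3-hydroxy-6,8a-dimethyl-1-{[(2Z)-2-methylbut-2-enoyl]oxy}-3-(propan-2-yl)-1,2,3,3a,4,5,8,8a-octahydroazulen-4-yl 4-hydroxybenzoate
Conditions: TBAF, AcOH, THF, 0 °C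
Reagents that add atoms: none
Why: Buffered fluoride cleavage of the aryl silyl ether frees the phenol and leaves both esters and the Z-enoate intact.

**Compound list**
1 | (S)-(+)-terpinen-4-ol, (1S)-4-methyl-1-(propan-2-yl)cyclohex-3-en-1-ol | CC1=CC[C@](O)(C(C)C)CC1 | starting material
2 | (1R,3R)-4-methyl-1-(propan-2-yl)cyclohex-4-ene-1,3-diol | O[C@@H]1C[C@@](O)(C(C)C)CC=C1C | intermediate
3 | (1R,3R)-3-[(4-methoxybenzyl)oxy]-4-methyl-1-(propan-2-yl)cyclohex-4-en-1-ol (not isolated) | COc1ccc(CO[C@@H]2C[C@@](O)(C(C)C)CC=C2C)cc1 | intermediate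
4 | {[(1R,5R)-5-[(4-methoxybenzyl)oxy]-4-methyl-1-(propan-2-yl)cyclohex-3-en-1-yl]oxy}trimethylsilane | COc1ccc(CO[C@@H]2C[C@@](O[Si](C)(C)C)(C(C)C)CC=C2C)cc1 | intermediate
5 | (3S,5R)-5-[(4-methoxybenzyl)oxy]-6-oxo-3-(propan-2-yl)-3-[(trimethylsilyl)oxy]heptanal (not isolated) | COc1ccc(CO[C@@H](C(C)=O)C[C@@](O[Si](C)(C)C)(C(C)C)CC=O)cc1 | intermediate
6 | (3R,5R)-3-[(4-methoxybenzyl)oxy]-2-methyl-5-(propan-2-yl)-5-[(trimethylsilyl)oxy]cyclopent-1-ene-1-carbaldehyde (not isolated) | COc1ccc(CO[C@@H]2C[C@@](O[Si](C)(C)C)(C(C)C)C(C=O)=C2C)cc1 | intermediate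
7 | (3R,5R)-5-hydroxy-3-[(4-methoxybenzyl)oxy]-2-methyl-5-(propan-2-yl)cyclopent-1-ene-1-carbaldehyde | COc1ccc(CO[C@@H]2C[C@@](O)(C(C)C)C(C=O)=C2C)cc1 | intermediate
8 | allylmagnesium bromide | C=CC[Mg]Br | starting material
9 | 1-[(3R,5R)-5-hydroxy-3-[(4-methoxybenzyl)oxy]-2-methyl-5-(propan-2-yl)cyclopent-1-en-1-yl]but-3-en-1-ol (carbinol epimers) | COc1ccc(CO[C@@H]2C[C@@](O)(C(C)C)C(C(O)CC=C)=C2C)cc1 | intermediate
10 | dipotassium alkoxide-enolate from the oxy-Cope rearrangement of 9 (enolate E/Z not defined; not isolated) | [K+].[K+].COc1ccc(CO[C@@H]2C[C@@]([O-])(C(C)C)C(=C[O-])[C@@]2(C)CC=C)cc1 | intermediate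
11 | 4-O-triethylsilyl ether/triethylsilyl enol ether of the C5 aldehyde (E/Z mixture; not isolated) | COc1ccc(CO[C@@H]2C[C@@](O[Si](CC)(CC)CC)(C(C)C)C(=CO[Si](CC)(CC)CC)[C@@]2(C)CC=C)cc1 | intermediate
12 | (1R,2R,3R,5R)-3-[(4-methoxybenzyl)oxy]-2-methyl-2-(prop-2-en-1-yl)-5-(propan-2-yl)-5-[(triethylsilyl)oxy]cyclopentane-1-carbaldehyde (not isolated) | COc1ccc(CO[C@@H]2C[C@@](O[Si](CC)(CC)CC)(C(C)C)[C@H](C=O)[C@@]2(C)CC=C)cc1 | intermediate
13 | (1R,2R,3R,5R)-5-hydroxy-3-[(4-methoxybenzyl)oxy]-2-methyl-2-(prop-2-en-1-yl)-5-(propan-2-yl)cyclopentane-1-carbaldehyde | COc1ccc(CO[C@@H]2C[C@@](O)(C(C)C)[C@H](C=O)[C@@]2(C)CC=C)cc1 | intermediate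
14 | (2-methylallyl)magnesium chloride | CC(=C)C[Mg]Cl | starting material
15 | (1S)-1-[(1S,2R,3R,5R)-5-hydroxy-3-[(4-methoxybenzyl)oxy]-2-methyl-2-(prop-2-en-1-yl)-5-(propan-2-yl)cyclopentyl]-3-methylbut-3-en-1-ol | COc1ccc(CO[C@@H]2C[C@@](O)(C(C)C)[C@H]([C@@H](O)CC(C)=C)[C@@]2(C)CC=C)cc1 | intermediate
16 | (1R,3R,3aS,4S,8aR)-1-[(4-methoxybenzyl)oxy]-6,8a-dimethyl-3-(propan-2-yl)-1,2,3,3a,4,5,8,8a-octahydroazulene-3,4-diol | COc1ccc(CO[C@@H]2C[C@@](O)(C(C)C)[C@@H]3[C@@H](O)CC(C)=CC[C@]32C)cc1 | intermediate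
17 | 4-[(tert-butyldimethylsilyl)oxy]benzoic acid | CC(C)(C)[Si](C)(C)Oc1ccc(cc1)C(O)=O | starting material
18 | 4-O-{4-[(tert-butyldimethylsilyl)oxy]benzoate} of 16 | COc1ccc(CO[C@@H]2C[C@@](O)(C(C)C)[C@@H]3[C@@H](OC(=O)c4ccc(O[Si](C)(C)C(C)(C)C)cc4)CC(C)=CC[C@]32C)cc1 | intermediate
19 | (1R,3R,3aS,4S,8aR)-1,3-dihydroxy-6,8a-dimethyl-3-(propan-2-yl)-1,2,3,3a,4,5,8,8a-octahydroazulen-4-yl 4-[(tert-butyldimethylsilyl)oxy]benzoate | O[C@@H]1C[C@@](O)(C(C)C)[C@@H]2[C@@H](OC(=O)c3ccc(O[Si](C)(C)C(C)(C)C)cc3)CC(C)=CC[C@]21C | intermediate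
20 | angelic acid, (2Z)-2-methylbut-2-enoic acid | C/C=C(/C)C(O)=O | starting material
21 | 1-O-angelate of 19 (aryl OTBS) | C/C=C(/C)C(=O)O[C@@H]1C[C@@](O)(C(C)C)[C@@H]2[C@@H](OC(=O)c3ccc(O[Si](C)(C)C(C)(C)C)cc3)CC(C)=CC[C@]21C | intermediate
22 | (1R,3R,3aS,4S,8aR)-3-hydroxy-6,8a-dimethyl-1-{[(2Z)-2-methylbut-2-enoyl]oxy}-3-(propan-2-yl)-1,2,3,3a,4,5,8,8a-octahydroazulen-4-yl 4-hydroxybenzoate | C/C=C(/C)C(=O)O[C@@H]1C[C@@](O)(C(C)C)[C@@H]2[C@@H](OC(=O)c3ccc(O)cc3)CC(C)=CC[C@]21C | target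

**Count and risks**
Total step count: 11. Longest linear sequence: 11 steps (1 → 22).

Most likely to fail, step 1: the Riley oxidation may favour the wrong face (or the methyl group) and can over-oxidise to the enone. The fallback sets out from 1 and returns at 2: the oxidation mixture is accepted, the epimeric (1R,3S)-4-methyl-1-(propan-2-yl)cyclohex-4-ene-1,3-diol F1 is isolated and its secondary allylic carbinol is inverted by a Mitsunobu reaction (4-nitrobenzoic acid, PPh3, DIAD, THF, 0 °C) to the cis-configured (1R,5R)-5-hydroxy-2-methyl-5-(propan-2-yl)cyclohex-2-en-1-yl 4-nitrobenzoate F2, which K2CO3/MeOH converts into 2. Stereocontrol then rests on an SN2 inversion and not on the face selectivity of the [2,3] shift.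

Most likely to fail, step 5: the potassium dienolate may fragment (retro-allylation), the allyl group may reach the wrong face, or the silyl trapping/equilibration sequence may lose material through β-elimination. The fallback sets out from 9 and returns at 11: both hydroxyls of 9 are silylated (TESOTf, 2,6-lutidine, CH2Cl2) to give the bis(triethylsilyl) ether F3, which undergoes a neutral thermal siloxy-Cope rearrangement (o-dichlorobenzene, 200–220 °C, sealed tube). This delivers the silyl enol ether 11 directly, so no β-oxygenated enolate is ever generated; methanolysis/equilibration and acid then continue as in step 5.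

Most likely to fail, step 6: if the magnesium chelate does not control the addition, the dipole-controlled (non-chelate) pathway gives the C6 epimer. The fallback sets out from 13 and returns at 16: the unselective methallylation gives 15 together with the C6-epimeric carbinol F4; ring-closing metathesis of the mixture gives 16 and the 6-epi bicyclic alcohol F5; Dess–Martin oxidation (NaHCO3, CH2Cl2) converges both on the β-hydroxy ketone F6; and Me4NBH(OAc)3 (MeCN/AcOH, −30 °C) delivers hydride intramolecularly from the 4β-O–B ester to the β-face of the C6 ketone, giving the 4β,6α-anti diol 16.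

**Further compounds**
F1 | step 1 | (1R,3S)-4-methyl-1-(propan-2-yl)cyclohex-4-ene-1,3-diol | O[C@H]1C[C@@](O)(C(C)C)CC=C1C
F2 | step 1 | (1R,5R)-5-hydroxy-2-methyl-5-(propan-2-yl)cyclohex-2-en-1-yl 4-nitrobenzoate | [O-][N+](=O)c1ccc(cc1)C(=O)O[C@@H]2C[C@@](O)(C(C)C)CC=C2C
F3 | step 5 | bis(triethylsilyl) ether of 9 (carbinol epimers) | COc1ccc(CO[C@@H]2C[C@@](O[Si](CC)(CC)CC)(C(C)C)C(C(O[Si](CC)(CC)CC)CC=C)=C2C)cc1
F4 | step 6 | C6 (carbinol) epimer of 15 | COc1ccc(CO[C@@H]2C[C@@](O)(C(C)C)[C@H]([C@H](O)CC(C)=C)[C@@]2(C)CC=C)cc1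
F5 | step 6 | C6 epimer of 16 (6β-alcohol) | COc1ccc(CO[C@@H]2C[C@@](O)(C(C)C)[C@@H]3[C@H](O)CC(C)=CC[C@]32C)cc1
F6 | step 6 | C6 ketone of 16 (4β-hydroxy-2β-PMB-oxy-dauc-8-en-6-one) | COc1ccc(CO[C@@H]2C[C@@](O)(C(C)C)[C@@H]3C(=O)CC(C)=CC[C@]32C)cc1
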